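**Retrosynthetic overview**
- Target ⇒ decanoylation of the primary alcohol; the Z-enal comes from i-Bu2AlH opening of a seven-membered lactone, itself made by a tethered Horner–Wadsworth–Emmons (HWE) reaction from O-26 onto a C7 ketone, so the ring fixes the alkene geometry.
- C7 ketone ⇐ Nef reaction of a secondary nitro group; C10 carbinol ⇐ methyl addition to the ring A ketone.
- Ring B (cyclopentane, formed second) ⇐ Brønsted-acid-catalysed carbonyl–ene closure of the C26 aldehyde onto the terminal alkene of the conjugated triene side chain (new reaction; sets C14 and C26).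
- Quaternary C11 ⇐ Michael addition of a 2-formylcyclohexanone to acrolein anti to the C6 chain; the triene is then built by a Wittig and an HWE olefination.
- Ring A (cyclohexane, formed first) ⇐ Claisen cyclisation of the adduct from an organocatalytic nitro-Michael addition of methyl 4-nitrobutanoate to an achiral enal (sets C6, the first stereocentre).

Assumption: locants follow the iridal convention (ring A = C6–C11, ring B = C11–C14 plus C26, enal C1/C2, oxypropyl chain C3–C5, side chain C15–C24); TBS = tert-butyldimethylsilyl; reagent 19 is the commercial racemate and its only stereocentre is erased in step 11; the nitro-bearing C7 is drawn as the trans epimer, though either epimer serves.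

**Step 1**
Reactants: 1 4-(TBS-oxy)butanal; 2 (triphenylphosphoranylidene)acetaldehyde
Product: 3 (E)-6-(TBS-oxy)hex-2-enal
Conditions: toluene, 80 °C
Reagents that add atoms: none
Why: Wittig olefination with the formyl-stabilised ylide gives the E enal selectively and creates no stereocentre.

**Step 2**
Reactants: 3 (E)-6-(TBS-oxy)hex-2-enal; 4 methyl 4-nitrobutanoate
Product: 5 methyl (5S)-5-[3-(TBS-oxy)propyl]-4-nitro-7-oxoheptanoate
Conditions: (R)-2-[diphenyl(trimethylsilyloxy)methyl]pyrrolidine (10 mol %), PhCO2H (20 mol %), MeOH, rt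
Reagents that add atoms: none
Why: Organocatalytic nitro-Michael addition through the E iminium ion, in which the (R)-diarylprolinol silyl ether shields one face so the nitronate carbon (C7) adds to the other face of C6, setting the first stereocentre (C6) from achiral materials.

**Step 3**
Reactants: 5 nitro aldehyde ester
Product: 6 (3S,4S)-3-[3-(TBS-oxy)propyl]-2-[(Z)-hydroxymethylidene]-4-nitrocyclohexan-1-one
Conditions: t-BuOK (2.5 equiv), THF, −78 to 0 °C; 1 M HCl
Reagents that add atoms: none
Why: Intramolecular Claisen (Dieckmann-type) condensation of the aldehyde enolate onto the methyl ester closes ring A, driven by formation of the stabilised 2-formyl ketone enolate, while the nitronate blocks retro-Michael cleavage and C6 is untouched.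

**Step 4**
Reactants: 6 2-(hydroxymethylidene) nitro ketone; 7 acrolein
Product: 8 (1S,5S,6S)-6-[3-(TBS-oxy)propyl]-5-nitro-2-oxo-1-(3-oxopropyl)cyclohexane-1-carbaldehyde
Conditions: Et3N (5 mol %), CH2Cl2, −20 °C
Reagents that add atoms: none
Why: Amine-catalysed Michael addition of the 2-formyl ketone enolate, in which allylic strain holds the C6 chain pseudoaxial so acrolein adds to the opposite face, making C11 quaternary with C12 trans and the formyl carbon C26 cis to the C6 chain; the far less acidic nitro group stays un-ionised.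

**Step 5**
Reactants: 8 keto dialdehyde; 9 2-(triphenylphosphoranylidene)propanal
Product: 10 (1S,5S,6S)-6-[3-(TBS-oxy)propyl]-1-[(3E)-4-methyl-5-oxopent-3-en-1-yl]-5-nitro-2-oxocyclohexane-1-carbaldehyde
Conditions: toluene, 60 °C
Reagents that add atoms: none
Why: Wittig olefination in which the stabilised ylide reacts only with the unhindered aliphatic aldehyde (not the neopentyl formyl group or the ketone) and gives the E trisubstituted enal.

**Step 6**
Reactants: 11 geranyl bromide; 12 triethyl phosphite
Product: 13 diethyl [(2E)-3,7-dimethylocta-2,6-dien-1-yl]phosphonate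
Conditions: neat, 130 °C
Reagents that add atoms: none
Why: Michaelis–Arbuzov reaction of the primary allylic bromide, which keeps the E geometry.

**Step 7**
Reactants: 10 enal keto aldehyde; 13 diethyl geranylphosphonate
Product: 14 (1S,5S,6S)-6-[3-(TBS-oxy)propyl]-5-nitro-2-oxo-1-[(3E,5E,7E)-4,8,12-trimethyltrideca-3,5,7,11-tetraen-1-yl]cyclohexane-1-carbaldehyde
Conditions: 13 (2.2 equiv), n-BuLi (2.1 equiv), THF, −78 °C; then 10, −78 to 0 °C; AcOH
Reagents that add atoms: none
Why: Horner–Wadsworth–Emmons olefination of the unhindered enal by the lithiated allylic phosphonate gives the new C16=C17 bond E, one equivalent of anion being spent on the nitro C–H.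

**Step 8**
Reactants: 14 triene keto aldehyde
Product: 15 spiro ketol with 26-hydroxyl cis to the C6 chain and the C14 tetraenyl group trans to that hydroxyl
Conditions: 3,3′-bis(2,4,6-triisopropylphenyl)-1,1′-binaphthalene-2,2′-diyl N-(trifluoromethylsulfonyl)phosphoramidate (10 mol %; matched enantiomer), 4 Å MS, toluene, −40 to −20 °C
Reagents that add atoms: none
Why: Proposed new method: a chiral Brønsted acid-catalysed carbonyl–ene cyclisation whose ene partner is the terminal trisubstituted alkene of a conjugated triene; the acid activates the C26 formyl group, whose oxygen turns toward the C6 side by dipole opposition to the C10 ketone, C14 closes ring B with the C15 unit trans to the new hydroxyl, and the phosphoramide anion held at the O–H removes a proton from the C15 methyl of the pentadienyl cation to leave the exo-methylene triene (the matched catalyst enantiomer is to be confirmed by screening both); the closest known reactions are chiral phosphoric-acid-type carbonyl–ene cyclisations of simple olefinic aldehydes and Lewis-acid citronellal-type ene closures.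

**Step 9**
Reactants: 15 spiro ketol
Product: 16 spiro nitro diol with the new C10 methyl cis to C12 and the C10 hydroxyl cis to C26
Conditions: MeLi (3.5 equiv), CeCl3 (3.5 equiv), THF, −78 °C; aq. NH4Cl
Reagents that add atoms: methyllithium, [Li]C
Why: Organocerium 1,2-addition to the hindered enolisable ketone from the ring A face opposite both C26 and the C6 chain, which gives the (10S) carbinol with methyl cis to C12.

**Step 10**
Reactants: 16 spiro nitro diol
Product: 18 spiro dihydroxy ketone with the carbonyl at C7, via sodium nitronate 17 (not isolated)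
Conditions: NaOMe (1.1 equiv), MeOH, 0 °C; then aq. TiCl3, NH4OAc, THF, rt
Reagents that add atoms: water, O
Why: Reductive Nef reaction in which TiCl3 reduces the nitronate to the imine, which hydrolyses to the C7 ketone at buffered pH that spares the triene, the silyl ether and the C6 configuration.

**Step 11**
Reactants: 18 spiro dihydroxy ketone; 19 2-(diethoxyphosphoryl)propanoic acid
Product: 21 seven-membered unsaturated lactone O26–C1(=O)–C2(CH3)=C7, via phosphonopropanoate ester 20 (not isolated)
Conditions: 19, DCC, DMAP (cat.), THF, rt; then LiCl, DBU, 40 °C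
Reagents that add atoms: none
Why: Steglich esterification of the only acylable (secondary C26) hydroxyl followed by intramolecular Horner–Wadsworth–Emmons olefination of the C7 ketone under Masamune–Roush conditions, the seven-membered ring forcing C1 cis to C6 and so fixing the Z tetrasubstituted alkene.

**Step 12**
Reactants: 21 unsaturated lactone
Product: 23 TBS-protected hydroxy Z-enal, via lactol 22 (not isolated)
Conditions: i-Bu2AlH (3 equiv), CH2Cl2, −78 °C; aq. Rochelle salt
Reagents that add atoms: none
Why: Partial reduction of the lactone stops at the aluminium lactolate at −78 °C, and on work-up the seven-membered lactol opens to the conjugated aldehyde and the free C26 hydroxyl with the alkene geometry retained.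

**Step 13**
Reactants: 23 TBS-protected hydroxy enal
Product: 24 deacyl target triol
Conditions: HF·pyridine, pyridine, THF, 0 °C to rt
Reagents that add atoms: none
Why: Buffered fluoride desilylation of the primary silyl ether leaves the enal, the triene and the tertiary alcohol intact.

**Step 14**
Reactants: 24 deacyl target triol; 25 decanoyl chloride
Product: 26 CNP0219877.1
Conditions: 25 (1.05 equiv), 2,4,6-collidine, CH2Cl2, −40 °C
Reagents that add atoms: none
Why: Selective acylation of the primary alcohol by one equivalent of acid chloride at low temperature in the presence of the hindered secondary and tertiary hydroxyls.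

**Compound list**
1 | 4-(tert-butyldimethylsilyloxy)butanal | O=CCCCO[Si](C)(C)C(C)(C)C | starting material
2 | (triphenylphosphoranylidene)acetaldehyde | O=CC=P(c1ccccc1)(c1ccccc1)c1ccccc1 | starting material
3 | (E)-6-(tert-butyldimethylsilyloxy)hex-2-enal | O=C/C=C/CCCO[Si](C)(C)C(C)(C)C | intermediate
4 | methyl 4-nitrobutanoate | COC(=O)CCC[N+](=O)[O-] | starting material
5 | methyl (5S)-5-[3-(TBS-oxy)propyl]-4-nitro-7-oxoheptanoate (both C4 epimers) | O=CC[C@H](CCCO[Si](C)(C)C(C)(C)C)C(CCC(=O)OC)[N+](=O)[O-] | intermediate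
6 | (3S,4S)-3-[3-(TBS-oxy)propyl]-2-[(Z)-hydroxymethylidene]-4-nitrocyclohexan-1-one (enol of the 2-formyl ketone; nitro trans to the chain) | O/C=C1/[C@H](CCCO[Si](C)(C)C(C)(C)C)[C@@H]([N+](=O)[O-])CCC1=O | intermediate
7 | acrolein | C=CC=O | starting material
8 | (1S,5S,6S)-6-[3-(TBS-oxy)propyl]-5-nitro-2-oxo-1-(3-oxopropyl)cyclohexane-1-carbaldehyde (formyl cis to the C6 chain) | O=CCC[C@@]1(C=O)[C@H](CCCO[Si](C)(C)C(C)(C)C)[C@@H]([N+](=O)[O-])CCC1=O | intermediate
9 | 2-(triphenylphosphoranylidene)propanal | CC(C=O)=P(c1ccccc1)(c1ccccc1)c1ccccc1 | starting material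
10 | (1S,5S,6S)-6-[3-(TBS-oxy)propyl]-1-[(3E)-4-methyl-5-oxopent-3-en-1-yl]-5-nitro-2-oxocyclohexane-1-carbaldehyde | O=C/C(C)=C/CC[C@@]1(C=O)[C@H](CCCO[Si](C)(C)C(C)(C)C)[C@@H]([N+](=O)[O-])CCC1=O | intermediate
11 | geranyl bromide | BrC/C=C(\C)CCC=C(C)C | starting material
12 | triethyl phosphite | CCOP(OCC)OCC | starting material
13 | diethyl [(2E)-3,7-dimethylocta-2,6-dien-1-yl]phosphonate | CCOP(=O)(OCC)C/C=C(\C)CCC=C(C)C | intermediate
14 | (1S,5S,6S)-6-[3-(TBS-oxy)propyl]-5-nitro-2-oxo-1-[(3E,5E,7E)-4,8,12-trimethyltrideca-3,5,7,11-tetraen-1-yl]cyclohexane-1-carbaldehyde | CC(C)=CCC/C(C)=C/C=C/C(C)=C/CC[C@@]1(C=O)[C@H](CCCO[Si](C)(C)C(C)(C)C)[C@@H]([N+](=O)[O-])CCC1=O | intermediate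
15 | spiro[4.5]decane ketol (6S,7S,11S,14R,26R): ring B with 26-OH and at C14 the (3E,5E)-6,10-dimethylundeca-1,3,5,9-tetraen-2-yl group trans to it; ring A with C10 ketone, 7-nitro and 6-[3-(TBS-oxy)propyl] cis to C26 | C=C(/C=C/C=C(\C)CCC=C(C)C)[C@H]1CC[C@]2([C@H](CCCO[Si](C)(C)C(C)(C)C)[C@@H]([N+](=O)[O-])CCC2=O)[C@@H]1O | intermediate
16 | spiro nitro diol (6S,7S,10S,11S,14R,26R): as 15 with C10 = C(CH3)(OH), methyl cis to C12 | C=C(/C=C/C=C(\C)CCC=C(C)C)[C@H]1CC[C@]2([C@H](CCCO[Si](C)(C)C(C)(C)C)[C@@H]([N+](=O)[O-])CC[C@]2(C)O)[C@@H]1O | intermediate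
17 | sodium C7-nitronate of 16 | C=C(/C=C/C=C(\C)CCC=C(C)C)[C@H]1CC[C@]2([C@H](CCCO[Si](C)(C)C(C)(C)C)C(=[N+]([O-])[O-])CC[C@]2(C)O)[C@@H]1O.[Na+] | intermediate
18 | spiro dihydroxy ketone (6S,10S,11S,14R,26R): 10,26-diol with C7 ketone, 3-O-TBS | C=C(/C=C/C=C(\C)CCC=C(C)C)[C@H]1CC[C@]2([C@H](CCCO[Si](C)(C)C(C)(C)C)C(=O)CC[C@]2(C)O)[C@@H]1O | intermediate
19 | 2-(diethoxyphosphoryl)propanoic acid (racemate) | CCOP(=O)(OCC)C(C)C(=O)O | starting material
20 | 26-O-[2-(diethoxyphosphoryl)propanoyl] ester of 18 | C=C(/C=C/C=C(\C)CCC=C(C)C)[C@H]1CC[C@]2([C@H](CCCO[Si](C)(C)C(C)(C)C)C(=O)CC[C@]2(C)O)[C@@H]1OC(=O)C(C)P(=O)(OCC)OCC | intermediate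
21 | tricyclic lactone (6R,10S,11S,14R,26R): O26–C1(=O)–C2(CH3)=C7 seven-membered ring, alkene Z by ring constraint | C=C(/C=C/C=C(\C)CCC=C(C)C)[C@H]1CC[C@]2([C@H](CCCO[Si](C)(C)C(C)(C)C)C=3CC[C@]2(C)O)[C@@H]1OC(=O)C=3C | intermediate
22 | lactol of 21 (C1 hemiacetal) | C=C(/C=C/C=C(\C)CCC=C(C)C)[C@H]1CC[C@]2([C@H](CCCO[Si](C)(C)C(C)(C)C)C=3CC[C@]2(C)O)[C@@H]1OC(O)C=3C | intermediate
23 | 3-O-TBS ether of the deacyl target (2Z,6R,10S,11S,14R,26R) | C=C(/C=C/C=C(\C)CCC=C(C)C)[C@H]1CC[C@]2([C@H](CCCO[Si](C)(C)C(C)(C)C)/C(=C(/C)C=O)CC[C@]2(C)O)[C@@H]1O | intermediate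
24 | deacyl target: 3,10,26-triol Z-enal (2Z,6R,10S,11S,14R,26R) | C=C(/C=C/C=C(\C)CCC=C(C)C)[C@H]1CC[C@]2([C@H](CCCO)/C(=C(/C)C=O)CC[C@]2(C)O)[C@@H]1O | intermediate
25 | decanoyl chloride | CCCCCCCCCC(=O)Cl | starting material
26 | CNP0219877.1 (2Z,6R,10S,11S,14R,16E,18E,26R) | C=C(/C=C/C=C(\C)CCC=C(C)C)[C@H]1CC[C@]2([C@H](CCCOC(=O)CCCCCCCCC)/C(=C(/C)C=O)CC[C@]2(C)O)[C@@H]1O | target

**Step count**
Total steps: 14. Longest linear sequence: 13 (steps 1–5 and 7–14; step 6 is the side branch).

**Three steps most likely to fail**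

Step 8 (the new ene closure). The pentadienyl cation could lose the wrong proton, be trapped by the new hydroxyl, or trigger polyene cyclisation.

Step 3 (Claisen closure of an aldehyde enolate onto an ester). Aldol oligomerisation or poor conversion is possible. The fallback sets out from 3 and returns at 6. Under the same prolinol silyl ether catalyst, 3 and 4-nitrobutanal undergo a nitro-Michael/aldol condensation domino to the cyclohexene carbaldehyde F1. Nucleophilic epoxidation (H2O2, NaOH, MeOH) gives the epoxy aldehyde F2. Isomerisation of the epoxy carbonyl unit with Pd(PPh3)4 and 1,2-bis(diphenylphosphino)ethane in toluene at 80 °C gives the 2-formyl ketone 6.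

Step 11 (one-pot esterification and seven-membered HWE on a hindered ketone). Slow ring closure or C6 epimerisation under base is possible. The fallback sets out from 18 and returns at 21. Intermolecular olefination of 18 with triethyl 2-phosphonopropanoate (NaH, 1,2-dimethoxyethane, 80 °C) gives, after separation from its geometric isomer, the Z unsaturated ethyl ester F3. Lactonisation of F3 onto the C26 hydroxyl with catalytic DBU gives 21.

**Further compounds**
F1 | step 3 | (6S)-6-[3-(TBS-oxy)propyl]-5-nitrocyclohex-1-ene-1-carbaldehyde | O=CC1=CCC[C@H]([N+](=O)[O-])[C@H]1CCCO[Si](C)(C)C(C)(C)C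
F2 | step 3 | 1,2-epoxide of F1 (epoxy aldehyde) | O=CC12OC1CC[C@H]([N+](=O)[O-])[C@H]2CCCO[Si](C)(C)C(C)(C)C
F3 | step 11 | ethyl (Z)-ester analogue of 23 (CO2Et in place of CHO) | C=C(/C=C/C=C(\C)CCC=C(C)C)[C@H]1CC[C@]2([C@H](CCCO[Si](C)(C)C(C)(C)C)/C(=C(/C)C(=O)OCC)CC[C@]2(C)O)[C@@H]1O
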